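Ring A (C1 depside carbonyl, C2 methyl, C3/C4 hydroxyls, C5 formyl, C6 hydroxyl) carries its C5 formyl and C6 hydroxyl side by side, with the C4 oxygen flanking C5 and only a hydrogen at C1. Both groups are therefore traced back to the C5≡C6 aryne and N,N-dimethylformamide: one fluoride-triggered insertion forms the C5–C and C6–O bonds at once, the C4 isopropoxy group dictating the orientation. The aryne precursor is an ortho-silylaryl triflate (silicon on C5, triflate on C6, isopropyl ethers on C3 and C4), made from 3-methylcatechol by steric C–H borylation/oxidation and carbamate-directed silylation. Iodination at C1, carbonylative coupling with the commercial ring B phenol and BCl3 deprotection finish the depside.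

Key step: step 6

Remark on the chemistry: ring A is the acyl ring, numbered as above, and ring B is the methyl benzoate ring. The target has no stereocentre, so no step has to set or preserve configuration.

Step 1
Reactants: 1 3-methylcatechol
Product: 2 1,2-diisopropoxy-3-methylbenzene
Conditions: 2-bromopropane (3 equiv), K2CO3 (3 equiv), MeCN, reflux, N2
Reagents that add atoms: 2-bromopropane, CC(C)Br
Why: Double Williamson etherification, in which the carbonate-generated catecholate displaces bromide twice and excess secondary halide makes up for competing elimination.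

Step 2
Reactants: 2 1,2-diisopropoxy-3-methylbenzene
Product: 4 3,4-diisopropoxy-5-methylphenol, via arylboronate 3 (not isolated)
Conditions: [Ir(OMe)(cod)]2 (1.5 mol %), 4,4'-di-tert-butyl-2,2'-bipyridine (3 mol %), B2pin2 (0.7 equiv), THF, 80 °C; then aq. NaOH, 30% aq. H2O2, 0 °C → rt
Reagents that add atoms: bis(pinacolato)diboron, CC1(C)OB(OC1(C)C)B1OC(C)(C)C(C)(C)O1 (boron carried only by 3); hydrogen peroxide, OO (oxygen of the phenol)
Why: Iridium-catalysed aromatic C–H borylation is sterically controlled, so boron should enter only at the one ring C–H without an ortho neighbour, and the boronate is then oxidised in the same flask by the usual boron-to-oxygen 1,2-aryl shift.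

Step 3
Reactants: 4 3,4-diisopropoxy-5-methylphenol
Product: 5 3,4-diisopropoxy-5-methylphenyl N-isopropylcarbamate
Conditions: isopropyl isocyanate (1.5 equiv), Et3N (0.2 equiv), CH2Cl2, rt
Reagents that add atoms: isopropyl isocyanate, CC(C)N=C=O
Why: Base-catalysed addition of the phenol to the isocyanate (carbamoylation) installs an N-monoalkyl carbamate, chosen because it directs ortho-metalation once N-silylated and can later be removed without nucleophiles that would attack a C–Si bond.

Step 4
Reactants: 5 3,4-diisopropoxy-5-methylphenyl N-isopropylcarbamate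
Product: 9 3,4-diisopropoxy-5-methyl-2-(trimethylsilyl)phenyl N-isopropylcarbamate, via N-silyl carbamate 6 (not isolated), via aryllithium 7 (not isolated), via bis-silyl carbamate 8 (not isolated)
Conditions: TBSOTf (1.05 equiv), TMEDA (1.1 equiv), Et2O, 0 °C → rt; then TMEDA (2 equiv), n-BuLi (2 equiv), −78 °C; then TMSCl, −78 °C → rt; aq. NaHSO4
Reagents that add atoms: chlorotrimethylsilane, C[Si](C)(C)Cl (tert-butyldimethylsilyl triflate, CC(C)(C)[Si](C)(C)OS(=O)(=O)C(F)(F)F, silylates nitrogen in 6 to 8 only)
Why: Directed ortho-metalation, in which the N-silylated carbamate and the meta isopropoxy oxygen cooperate to steer n-BuLi/TMEDA to the C–H between them and not to the one beside the methyl group, after which chlorotrimethylsilane traps the aryllithium and the acidic work-up removes the labile N-silyl group.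

Step 5
Reactants: 9 3,4-diisopropoxy-5-methyl-2-(trimethylsilyl)phenyl N-isopropylcarbamate
Product: 11 3,4-diisopropoxy-5-methyl-2-(trimethylsilyl)phenyl trifluoromethanesulfonate, via silylphenol 10 (not isolated)
Conditions: DBU (1.5 equiv), Et2NH (1.2 equiv), MeCN, 40 °C; then PhNTf2 (1.5 equiv), 40 °C
Reagents that add atoms: N-phenylbis(trifluoromethanesulfonimide), O=S(=O)(N(c1ccccc1)S(=O)(=O)C(F)(F)F)C(F)(F)F
Why: E1cB carbamate cleavage followed by O-sulfonylation, in which DBU removes the N–H proton, the phenoxide of 10 is expelled together with isopropyl isocyanate (scavenged by diethylamine as a urea) and the phenoxide is triflated in the same flask.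

Step 6
Reactants: 11 3,4-diisopropoxy-5-methyl-2-(trimethylsilyl)phenyl trifluoromethanesulfonate; 12 N,N-dimethylformamide
Product: 16 6-hydroxy-2,3-diisopropoxy-4-methylbenzaldehyde, via aryne 13 (not isolated), via benzoxete aminal 14 (not isolated), via quinone methide 15 (not isolated)
Conditions: CsF (3 equiv), anhydrous 12 as solvent (about 0.05 M), 25 → 50 °C; then H2O, rt
Reagents that add atoms: N,N-dimethylformamide (12), CN(C)C=O; water, O
Why: Fluoride attacks silicon and the aryl anion expels triflate to give aryne 13, whose triple bond is polarised by the inductively withdrawing C4 isopropoxy group so that the carbonyl oxygen of 12 adds to C6 and the resulting C5 aryl anion, stabilised by the adjacent C4–O bond, closes onto the iminium carbon. This is the known insertion of arynes from ortho-silylaryl triflates into the C=O bond of formamides, a formal [2+2] addition that gives a salicylaldehyde after hydrolysis. The only ring formed is the transient four-membered oxete of 14, closed stepwise by 4-exo-trig attack of the aryl anion on the iminium ion; it opens electrocyclically to quinone methide 15, which water hydrolyses, so no ring remains, the formyl C–H and the C6 oxygen coming from 12 and the aldehyde oxygen from water. No stereocentre survives, since the aminal carbon of 14 is racemic and is destroyed. The step needs regioselectivity (oxygen at C6, carbon at C5), which the C4 alkoxy group beside the triple bond secures through inductive distortion and steric shielding of C5, while the hydrogen at C1 exerts no counter-bias; anhydrous 12 as solvent at high dilution should keep a second aryne from intercepting 15.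

Step 7
Reactants: 16 6-hydroxy-2,3-diisopropoxy-4-methylbenzaldehyde
Product: 17 2-hydroxy-3-iodo-5,6-diisopropoxy-4-methylbenzaldehyde
Conditions: NIS (1.05 equiv), MeCN, 0 °C → rt
Reagents that add atoms: N-iodosuccinimide, O=C1CCC(=O)N1I
Why: Electrophilic aromatic iodination can only occur at C1, the single unsubstituted ring carbon (ortho to the free phenol, para to the C4 ether), and an iodide is chosen to ease the later oxidative addition at a doubly flanked carbon.

Step 8
Reactants: 17 2-hydroxy-3-iodo-5,6-diisopropoxy-4-methylbenzaldehyde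
Product: 18 3-iodo-2,5,6-triisopropoxy-4-methylbenzaldehyde
Conditions: 2-bromopropane (4 equiv), K2CO3 (3 equiv), DMF, 60 °C
Reagents that add atoms: 2-bromopropane, CC(C)Br
Why: Williamson etherification of the acidic salicylaldehyde-type phenol masks the C6 hydroxyl so that it cannot compete as a nucleophile in the carbonylation, with a group that leaves in the last step together with the other two ethers.

Step 9
Reactants: 18 3-iodo-2,5,6-triisopropoxy-4-methylbenzaldehyde; 19 methyl 2,4-dihydroxy-3,6-dimethylbenzoate
Product: 20 methyl 4-[(3-formyl-2,4,5-triisopropoxy-6-methylbenzoyl)oxy]-2-hydroxy-3,6-dimethylbenzoate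
Conditions: Pd(OAc)2 (5 mol %), Xantphos (6 mol %), Et3N (3 equiv), CO (1 atm), 19 (1.5 equiv), toluene, 80 °C
Reagents that add atoms: carbon monoxide, [C-]#[O+]
Why: Heck-type carbonylative esterification (aryloxycarbonylation), in which the aryl iodide adds oxidatively to zerovalent palladium, CO inserts to an aroyl–palladium species held by the wide-bite-angle diphosphine, and the acyl group is transferred to the 4-hydroxyl of 19, the 2-hydroxyl being hydrogen-bonded to the ester carbonyl and flanked on both sides.

Step 10
Reactants: 20 methyl 4-[(3-formyl-2,4,5-triisopropoxy-6-methylbenzoyl)oxy]-2-hydroxy-3,6-dimethylbenzoate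
Product: 21 methyl 4-[(3-formyl-2,4,5-trihydroxy-6-methylbenzoyl)oxy]-2-hydroxy-3,6-dimethylbenzoate (CNP0216802.0)
Conditions: BCl3 (6 equiv), CH2Cl2, −78 → 0 °C; then H2O
Reagents that add atoms: none
Why: Lewis-acid ether dealkylation, in which BCl3 coordinates each ether oxygen (helped by chelation to the neighbouring carbonyl or oxygen) and chloride removes the secondary alkyl group as 2-chloropropane, conditions that aryl esters, methyl esters and the aldehyde tolerate, so that hydrolytic work-up of the aryl borates should release the target.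

Compound list
1 | 3-methylcatechol (3-methylbenzene-1,2-diol) | Cc1cccc(O)c1O | starting material
2 | 1,2-diisopropoxy-3-methylbenzene | Cc1cccc(OC(C)C)c1OC(C)C | intermediate
3 | 2-(3,4-diisopropoxy-5-methylphenyl)-4,4,5,5-tetramethyl-1,3,2-dioxaborolane | Cc1cc(B2OC(C)(C)C(C)(C)O2)cc(OC(C)C)c1OC(C)C | intermediate (not isolated)
4 | 3,4-diisopropoxy-5-methylphenol | Cc1cc(O)cc(OC(C)C)c1OC(C)C | intermediate
5 | 3,4-diisopropoxy-5-methylphenyl N-isopropylcarbamate | CC(C)NC(=O)Oc1cc(C)c(OC(C)C)c(OC(C)C)c1 | intermediate
6 | 3,4-diisopropoxy-5-methylphenyl N-(tert-butyldimethylsilyl)-N-isopropylcarbamate | CC(C)N(C(=O)Oc1cc(C)c(OC(C)C)c(OC(C)C)c1)[Si](C)(C)C(C)(C)C | intermediate (not isolated)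
7 | 2-lithio derivative of 6 (lithium on the ring carbon between the carbamate oxygen and the neighbouring isopropoxy group) | [Li]c1c(OC(=O)N(C(C)C)[Si](C)(C)C(C)(C)C)cc(C)c(OC(C)C)c1OC(C)C | intermediate (not isolated)
8 | 3,4-diisopropoxy-5-methyl-2-(trimethylsilyl)phenyl N-(tert-butyldimethylsilyl)-N-isopropylcarbamate | CC(C)N(C(=O)Oc1cc(C)c(OC(C)C)c(OC(C)C)c1[Si](C)(C)C)[Si](C)(C)C(C)(C)C | intermediate (not isolated)
9 | 3,4-diisopropoxy-5-methyl-2-(trimethylsilyl)phenyl N-isopropylcarbamate | CC(C)NC(=O)Oc1cc(C)c(OC(C)C)c(OC(C)C)c1[Si](C)(C)C | intermediate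
10 | 3,4-diisopropoxy-5-methyl-2-(trimethylsilyl)phenol (formed as its amidinium phenoxide) | Cc1cc(O)c([Si](C)(C)C)c(OC(C)C)c1OC(C)C | intermediate (not isolated)
11 | 3,4-diisopropoxy-5-methyl-2-(trimethylsilyl)phenyl trifluoromethanesulfonate | Cc1cc(OS(=O)(=O)C(F)(F)F)c([Si](C)(C)C)c(OC(C)C)c1OC(C)C | intermediate
12 | N,N-dimethylformamide | CN(C)C=O | starting material
13 | 3,4-diisopropoxy-5-methylbenzyne (1,2-didehydro-3,4-diisopropoxy-5-methylbenzene, the C5≡C6 aryne of ring A) | CC1=CC#CC(OC(C)C)=C1OC(C)C | intermediate (not isolated)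
14 | 3,4-diisopropoxy-N,N,5-trimethyl-2H-benzoxet-2-amine (racemic at the aminal carbon) | CN(C)C1Oc2cc(C)c(OC(C)C)c(OC(C)C)c12 | intermediate (not isolated)
15 | 6-[(dimethylamino)methylidene]-4,5-diisopropoxy-3-methylcyclohexa-2,4-dien-1-one (exocyclic C=C geometry not defined) | CN(C)C=C1C(=O)C=C(C)C(OC(C)C)=C1OC(C)C | intermediate (not isolated)
16 | 6-hydroxy-2,3-diisopropoxy-4-methylbenzaldehyde | CC(C)Oc1c(C)cc(O)c(C=O)c1OC(C)C | intermediate
17 | 2-hydroxy-3-iodo-5,6-diisopropoxy-4-methylbenzaldehyde | CC(C)Oc1c(C)c(I)c(O)c(C=O)c1OC(C)C | intermediate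
18 | 3-iodo-2,5,6-triisopropoxy-4-methylbenzaldehyde | CC(C)Oc1c(C)c(I)c(OC(C)C)c(C=O)c1OC(C)C | intermediate
19 | methyl 2,4-dihydroxy-3,6-dimethylbenzoate | COC(=O)c1c(C)cc(O)c(C)c1O | starting material
20 | methyl 4-[(3-formyl-2,4,5-triisopropoxy-6-methylbenzoyl)oxy]-2-hydroxy-3,6-dimethylbenzoate | COC(=O)c1c(C)cc(OC(=O)c2c(C)c(OC(C)C)c(OC(C)C)c(C=O)c2OC(C)C)c(C)c1O | intermediate
21 | methyl 4-[(3-formyl-2,4,5-trihydroxy-6-methylbenzoyl)oxy]-2-hydroxy-3,6-dimethylbenzoate (CNP0216802.0) | COC(=O)c1c(C)cc(OC(=O)c2c(C)c(O)c(O)c(C=O)c2O)c(C)c1O | target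

Total step count: 10. Longest linear sequence: 10 steps (1 to 21); phenol 19 is purchased and enters at step 9.

Steps most likely to fail

Step 6 (key step). The aryne or the ring-opened quinone methide may be intercepted by a second aryne (over-arylation to diaryl ether or xanthene-type material), or the formamide oxygen may add with the reverse orientation. The fallback sets out from phenol 4 and comes back at aldehyde 16, fixing the regiochemistry by directed ortho-metalation instead of aryne polarisation. Phenol 4 would be protected with MOMCl and iPr2NEt (CH2Cl2, 0 °C → rt) as 1,2-diisopropoxy-5-(methoxymethoxy)-3-methylbenzene F1. n-BuLi (THF, 0 °C) should deprotonate the position between the acetal and isopropoxy oxygens to give [2,3-diisopropoxy-6-(methoxymethoxy)-4-methylphenyl]lithium F2. Quenching with 12 would give 2,3-diisopropoxy-6-(methoxymethoxy)-4-methylbenzaldehyde F3, and aq. HCl in THF (40 °C) should remove the acetal to deliver 16.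

Step 9. Oxidative addition and CO insertion may be sluggish at a carbon flanked by methyl and isopropoxy groups, protodeiodination may compete, or the hindered phenol may capture the aroyl–palladium species poorly. The fallback sets out from iodide 18 and comes back at 20, replacing the catalytic carbonylation by carboxylation of an aryllithium and a classical depside esterification. Aldehyde 18 would be masked with HC(OMe)3 and catalytic TsOH in MeOH as 1-(dimethoxymethyl)-3-iodo-2,5,6-triisopropoxy-4-methylbenzene F4. Iodine–lithium exchange (n-BuLi, THF, −78 °C) would give [3-(dimethoxymethyl)-2,4,5-triisopropoxy-6-methylphenyl]lithium F5, and CO2 should convert it into 3-(dimethoxymethyl)-2,4,5-triisopropoxy-6-methylbenzoic acid F6. Aq. HCl in THF would unmask 3-formyl-2,4,5-triisopropoxy-6-methylbenzoic acid F7. Activation as the mixed anhydride with (CF3CO)2O in toluene (rt) in the presence of 19 should acylate its 4-hydroxyl and give 20.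

Step 4. Deprotonation may drift to the ortho position beside the methyl group, or external silylation of the crowded aryllithium may be slow enough for the carbamoyl group to migrate (anionic ortho-Fries rearrangement). The fallback sets out from phenol 4 and comes back at triflate 11, forming the C–Si bond by intramolecular oxygen-to-carbon silyl migration. Phenol 4 would be taken through the same 1,2-diisopropoxy-5-(methoxymethoxy)-3-methylbenzene F1 and [2,3-diisopropoxy-6-(methoxymethoxy)-4-methylphenyl]lithium F2 as above, the smaller and more strongly coordinating acetal improving site control. Quenching with I2 would give 2-iodo-3,4-diisopropoxy-1-(methoxymethoxy)-5-methylbenzene F8, and aq. HCl in THF would give 2-iodo-3,4-diisopropoxy-5-methylphenol F9. (Me3Si)2NH in THF at reflux would form (2-iodo-3,4-diisopropoxy-5-methylphenoxy)trimethylsilane F10. n-BuLi (−78 °C) would generate [2,3-diisopropoxy-4-methyl-6-(trimethylsilyloxy)phenyl]lithium F11, which should undergo retro-Brook rearrangement to the lithium salt of 10. Tf2O in the same flask would then give 11.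

Further compounds
F1 | step 6 | 1,2-diisopropoxy-5-(methoxymethoxy)-3-methylbenzene | COCOc1cc(C)c(OC(C)C)c(OC(C)C)c1
F2 | step 6 | [2,3-diisopropoxy-6-(methoxymethoxy)-4-methylphenyl]lithium | [Li]c1c(OCOC)cc(C)c(OC(C)C)c1OC(C)C
F3 | step 6 | 2,3-diisopropoxy-6-(methoxymethoxy)-4-methylbenzaldehyde | COCOc1cc(C)c(OC(C)C)c(OC(C)C)c1C=O
F4 | step 9 | 1-(dimethoxymethyl)-3-iodo-2,5,6-triisopropoxy-4-methylbenzene | COC(OC)c1c(OC(C)C)c(I)c(C)c(OC(C)C)c1OC(C)C
F5 | step 9 | [3-(dimethoxymethyl)-2,4,5-triisopropoxy-6-methylphenyl]lithium | COC(OC)c1c(OC(C)C)c([Li])c(C)c(OC(C)C)c1OC(C)C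
F6 | step 9 | 3-(dimethoxymethyl)-2,4,5-triisopropoxy-6-methylbenzoic acid | COC(OC)c1c(OC(C)C)c(C(=O)O)c(C)c(OC(C)C)c1OC(C)C
F7 | step 9 | 3-formyl-2,4,5-triisopropoxy-6-methylbenzoic acid | O=Cc1c(OC(C)C)c(C(=O)O)c(C)c(OC(C)C)c1OC(C)C
F8 | step 4 | 2-iodo-3,4-diisopropoxy-1-(methoxymethoxy)-5-methylbenzene | COCOc1cc(C)c(OC(C)C)c(OC(C)C)c1I
F9 | step 4 | 2-iodo-3,4-diisopropoxy-5-methylphenol | Cc1cc(O)c(I)c(OC(C)C)c1OC(C)C
F10 | step 4 | (2-iodo-3,4-diisopropoxy-5-methylphenoxy)trimethylsilane | Cc1cc(O[Si](C)(C)C)c(I)c(OC(C)C)c1OC(C)C
F11 | step 4 | [2,3-diisopropoxy-4-methyl-6-(trimethylsilyloxy)phenyl]lithium | [Li]c1c(O[Si](C)(C)C)cc(C)c(OC(C)C)c1OC(C)C
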